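**Quick answer.** If your hunch was a flask finished by 20 min, the earlier runs argued otherwise: between 15.0 min and 25.0 min, alpha still gained 2 percentage points of the charge as target and epsilon 2.3 points.

the same everywhere: gas phase 47 mM (held)

| flask | substrate | protic impurity | remark | time |
|---|---|---|---|---|
| alpha | 0.13 M | 0.010 M | run made earlier |  |
| epsilon | 0.30 M | 0.010 M | run made earlier |  |
| flask | 0.20 M | 0.0100 M |  | 20 min |

| run | time / min | target / % |
|---|---|---|
| alpha | 4.00 | 3.8 |
| alpha | 8.00 | 8.2 |
| alpha | 12.0 | 11.6 |
| alpha | 15.0 | 12.9 |
| alpha | 20.0 | 14.0 |
| alpha | 25.0 | 14.9 |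
| epsilon | 4.00 | 3.2 |
| epsilon | 8.00 | 6.7 |
| epsilon | 12.0 | 9.1 |
| epsilon | 15.0 | 9.8 |
| epsilon | 20.0 | 11.5 |
| epsilon | 25.0 | 12.1 |

(each reading ± 0.3 percentage points)

- at the start none of the gas is dissolved
- what may be going on: target <-> isomer of the product; substrate -> side product; dissolved gas + protic impurity -> quenched reagent; substrate + dissolved gas -> target; gas phase <-> dissolved gas

* the target standing at 20 min, as a percentage of the substrate charged
* concentration of dissolved gas in solution at 20 min, in percent of saturation

**Fade time.** Alpha gained 4.4 points between 4.00 min and 8.00 min, so I compared that slope with the late one and read 8.21 min as the fade time, the time in which the rate of target making falls by a factor e, an apparent first-order decay time. Epsilon read 10.5 min, and both carry the scatter of the readings. Late slope times fade estimated 1.6 points more target for alpha after 20.0 min, if the fade held.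

**The forecast.** My forecast fitted the reciprocal yield as linear in substrate and gave 12.8% of target. For the gas it said 88% of saturation: “Dissolved gas should therefore be near saturation, though this estimate is loose.”

**The result.** The flask gave 12.8% of target, and its gas stood at 66.5% of saturation, below the forecast.

    target ⇌ isomer of the product (K = 0.520, k = 0.0110 min⁻¹)
    substrate → side product (k = 0.120 min⁻¹)
    dissolved gas + protic impurity → quenched reagent (k = 5.00 M⁻¹ min⁻¹)
    substrate + dissolved gas → target (k = 1.70 M⁻¹ min⁻¹)
    gas phase ⇌ dissolved gas, rate k5*(csat - [dissolved gas]) (kL = 0.120 min⁻¹)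

**Not at rest.** From the 4.41% of the same flask read at 5.0 min and its 8.88% at 10.0 min, alpha's fade reckons the target at 12.6% at 20 min. Yet 21.9 fades later, at 200 min, the flask had still changed: substrate went from 4.8% to 0%, target from 12.8% to 10.5%, isomer of the product from 1.49% to 5.43%, and dissolved gas from 66.5% to 100% of saturation.

(Readings and results come from a simulation for substances that don't exist, noise included.)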